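Against the even count, where each equivalent of Z, the reagent in the second phase, ends as one D, the product, for as long as the substrate G lasts, Sunday's flask, the one you are taking over, returns far less: its readings from 25.0 h to 60.0 h average 21.2% of the G charged, and dividing by the 1.5 equiv of Z gives 14.2%, the return (a reagent efficiency), meaning the D at the plateau per equivalent of Z charged, well short of the 66.7% that the even count reaches in this flask when the G charged is used up.

all flasks: G 0.050 M
- Sunday's: Z 1.5 equiv; temperature 60 °C; the very flask that is asked about, followed so far
- Monday's: Z 3 equiv; temperature 55 °C; run made earlier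
- flask: Z 1.50 equiv; temperature 60 °C; time 4.0 d; volume of the second phase over the first 2.0

- Sunday's (time / h: D / %): 5.00: 17.0; 8.00: 19.1; 10.0: 19.4; 15.0: 20.3; 25.0: 21.1; 40.0: 21.4; 60.0: 21.2
- Monday's (time / min: D / %): 15.0: 3.2; 30.0: 6.3; 50.0: 9.2; 60.0: 11.0; 80.0: 12.8; 90.0: 13.6; 120: 16.0

(readings scatter by 0.3 percentage points)

- in the second phase: Z; everything else is in the first
- charges count per volume of the first phase; a concentration in a rate is the amount of a species over the volume of its own phase; every rate counts per litre of the first phase
- what is taken out of D is counted as made
- candidate steps: E <-> Z; G + E -> D; E + D -> X; E -> L; 2 E -> Q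
- the earlier runs hold the two phases in the same ratio of volumes as the flask asked about
- additions bring no volume worth counting

- red: at 4.0 d add G, 50.0% of the amount charged, then wait 4.0 d
- ochre: at 4.0 d raise the temperature by 15 K, then wait 4.0 d
- amber: change nothing and wait 4.0 d more
- grey: at 4.0 d take out 90% of the D then present, then wait 4.0 d

* D, in percent of the G first charged, at 4.0 d
* the remedy with the largest gain of D, or "none" below 2 percentage points (red / ochre / amber / grey / none)
* D present, with what was taken out counted in, in percent of the G first charged, after red
* D present, with what was taken out counted in, in percent of the G first charged, after grey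

Over that stretch of Sunday's flask the last reading of D stands 0.1 percentage points above the first, less than the scatter of 0.3 points, so my own reckoning for 4.0 d is the return times the equivalents, 21.2%, and my note to you is to leave this flask alone, since I expect no remedy to pay. The forecast gives 21.3% now, 21.3% after red, 21.3% after grey and none as the best remedy, on the ground that “the reagent must be dying”.

The forecast held: the flask gives 21.1% at 4.0 d, a return of 14.0%, with 21.1% after red, 21.1% after grey and none as the best remedy.

    E ⇌ Z, rate k1*([E] - [Z]/K1) per volume of the first phase (partition coefficient = 0.928, kL = 16.6 h⁻¹)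
    G + E → D (k = 4.72 M⁻¹ h⁻¹, Ea = 60.0 kJ mol⁻¹)
    E + D → X (k = 12.2 M⁻¹ h⁻¹, Ea = 77.0 kJ mol⁻¹)
    E → L (k = 6.42 × 10⁻⁴ h⁻¹, Ea = 120 kJ mol⁻¹)
    2 E → Q (k = 21.3 M⁻¹ h⁻¹, Ea = 77.0 kJ mol⁻¹)
    (constants at 60 °C)

At 96.0 h Sunday's flask holds 59.4% of its G but only 6.15 × 10⁻⁷ M of E, the reagent in the reaction phase, and at that E the half-life of G through the step making D is 10000 d, far longer than the 4.0 d of further waiting. A further flask like this one, but with 0.12 M of G at the same equivalents, gets 21.2% from the return, and its computed D is 21.1%.

The numbers in the tables are simulated on assumed constants; noise was put on by code.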